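The numbers in the tables were computed on assumed constants; noise was put on by code.

Divide the left-handed substrate by the right-handed substrate at each moment and call this ratio r; the excess of right-handed substrate is then one minus r, over one plus r. Turned around, the wanted excess becomes a wanted ratio, one minus the excess over one plus the excess, r* = 0.0256.

- Saturday's: left-handed substrate 0.50 mM; right-handed substrate 0.50 mM; gas 0.055 mM (held); free catalyst 85 µM; the very flask that is asked about, followed so far
- flask: left-handed substrate 0.50 mM; gas 0.055 mM (held); free catalyst 85 µM; right-handed substrate 0.50 mM; time 6.0 min

Saturday's run (percent of the left-handed substrate and right-handed substrate together charged)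

| time / s | right-handed substrate / % | left-handed substrate / % |
|---|---|---|
| 15.0 | 50.3 | 44.8 |
| 40.0 | 50.2 | 32.0 |
| 80.0 | 48.6 | 16.3 |
| 120 | 47.6 | 5.4 |

(readings scatter by 1 percentage point)

- whether the excess of right-handed substrate over left-handed substrate among what is left of the two reaches 95% by 6.0 min (yes / no)
- the highest excess of right-handed substrate over left-handed substrate among what is left of the two up to 6.0 min

- free catalyst is single-handed; left-handed substrate and right-handed substrate are mirror images of each other, charged as a racemate, each of them at the stated concentration
- the numbers in the tables scatter with a standard deviation of 1 percentage point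
- at the start none of the gas is in solution

At the start of Saturday's run none of the gas is in solution, yet left-handed substrate already reads 44.8% after 15.0 s. Through the middle it falls to 16.3% at 80.0 s, while right-handed substrate reads 2.4 percentage points below its charge at 120 s, against a scatter of 1 point. The two log-losses at that reading stand at 45.2 to one, a rough reading of the selectivity factor.

So r moves through left-handed substrate. At 120 s Saturday's run reads r = 0.113, which is 4.41 times r*. With right-handed substrate at its reading, r* asks for left-handed substrate of 1.22% of the two charged together.

The reckoning here assumes that the last log-slope read, 0.0276 s⁻¹, holds. It then takes 53.8 s more, so this estimate puts the crossing at 2.90 min, earlier than 6.0 min.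

The forecast says yes with a top of 99.7%, on the ground that “the excess keeps climbing”.

The flask answers yes, with a top excess of 99.9%.

    reagent + free catalyst + left-handed substrate → free catalyst + left-handed product (k = 2.59 × 10⁷ M⁻² s⁻¹)
    reagent + free catalyst + right-handed substrate → free catalyst + right-handed product (k = 2.69 × 10⁵ M⁻² s⁻¹)
    gas ⇌ reagent, rate k3*(csat - [reagent]) (kL = 0.0966 s⁻¹)
    reagent + free catalyst → spent catalyst (k = 283 M⁻¹ s⁻¹)
    left-handed product ⇌ right-handed product (k = 0.0688 s⁻¹)

In the flask the wanted excess arrives at 2.53 min, when 48.1% of right-handed substrate is left. Multiplied by r*, that puts left-handed substrate at 1.23% at the crossing. At 6.00 min the flask holds left-handed substrate at 0.0257% against 46.2% of right-handed substrate, a ratio 46.0 times below r*.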